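**Two steps.** A one-step world is not this one: Friday's flask, with 1.43 equivalents of incoming ligand per starting complex, reads 49% complex with two exchanged at 40.0 min. Both exchanges run, so I want one quantity for how they share the ligand.

| flask | starting complex | incoming ligand | leaving ligand | remark | time |
|---|---|---|---|---|---|
| Friday's | 0.021 M | 0.030 M | 0.042 M | run made earlier |  |
| Sunday's | 0.021 M | 0.088 M | 0.042 M | run made earlier |  |
| gamma | 0.021 M | 0.0630 M | 0.0420 M |  | 80 min |
| alpha | 0.021 M | 0.0252 M | 0.0420 M |  | 80 min |

| run | time / min | complex with one exchanged / % | complex with two exchanged / % |
|---|---|---|---|
| Friday's | 6.00 | 46 | 42 |
| Friday's | 12.0 | 46 | 45 |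
| Friday's | 15.0 | 45 | 50 |
| Friday's | 25.0 | 48 | 49 |
| Friday's | 30.0 | 45 | 49 |
| Friday's | 40.0 | 46 | 49 |
| Sunday's | 6.00 | 3 | 101 |
| Sunday's | 12.0 | 0 | 98 |
| Sunday's | 15.0 | 2 | 100 |
| Sunday's | 25.0 | 0 | 101 |
| Sunday's | 30.0 | 1 | 97 |
| Sunday's | 40.0 | 0 | 98 |

(standard deviation of a reading: 1.5 percentage points)

- what was read earlier has a scatter of 1.5 percentage points, one standard deviation
- steps under discussion: starting complex + incoming ligand -> leaving ligand + complex with one exchanged; complex with one exchanged + incoming ligand -> leaving ligand + complex with two exchanged; complex with two exchanged -> over-reaction product

* which of these holds the largest part of the starting complex at the end of gamma (starting complex / complex with two exchanged / complex with one exchanged)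
* which of these holds the largest part of the starting complex at the end of alpha (starting complex / complex with two exchanged / complex with one exchanged)
* complex with one exchanged at the end of alpha, in percent of the starting complex charged

**The ladder.** The first rung is exchange: Sunday's flask reads 101% complex with two exchanged at 6.00 min, earlier than the asked 80 min. The next rung is the plateau: Friday's last readings hold 1.44 equivalents of ligand, matching the charge, so I take Friday's composition as set by the charge. The last rung is over-reaction: Sunday's reading of complex with two exchanged differs by 3 percentage points between 6.00 min and 40.0 min, against a scatter of 1.5 points, and I neglect over-reaction as a small correction.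

**The balance.** Counting ligand on the plateau, with the charged ligand taken as found in the two exchanged complexes and over-reaction neglected, [complex with two exchanged] minus [starting complex] equals the equivalents charged less one, in units of the charged complex. That excess is 0.429 for Friday's flask and 0.200 for alpha. Gamma carries 3.00 equivalents, more than double exchange takes, so I expect complex with two exchanged to lead there.

**The quotient.** Friday's mean of 46.0% complex with one exchanged, with the balance, leaves the small remainder of 5.57% starting complex. The plateau quotient, [starting complex] times [complex with two exchanged] over [complex with one exchanged] squared, reads 0.128.

**My reckoning.** Holding that quotient and alpha's balance, I get 12.2% starting complex and 55.6% complex with one exchanged.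

**The forecast.** It names complex with two exchanged for gamma and complex with one exchanged for alpha, with 55% (range 51% to 60%), just under my figure: “The one-exchanged complex dominates at about 55%”.

**The result.** Gamma ends with 97.9% complex with two exchanged, and alpha ends with 53.3% complex with one exchanged, its largest part.

    starting complex + incoming ligand → leaving ligand + complex with one exchanged (k = 60.0 M⁻¹ min⁻¹)
    complex with one exchanged + incoming ligand → leaving ligand + complex with two exchanged (k = 23.0 M⁻¹ min⁻¹)
    complex with two exchanged → over-reaction product (k = 2.70 × 10⁻⁴ min⁻¹)

**The quotient again.** Alpha's incoming ligand, the limiting reagent, stands at 0% of its charge at 80.0 min. For the neighbour of alpha charged with 0.010 M of incoming ligand, the excess is −0.524, and the quotient read on Friday's flask gives 56.1% starting complex and 40.2% complex with one exchanged. That neighbour holds 57.1% starting complex and 38.2% complex with one exchanged.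

(The numbers in the tables come from a simulation for substances that don't exist.)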